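**Assumptions.** The target is read as the 4′-O-prenyl ether of the kuwanon H skeleton, with the cyclohexene all-trans and (1S,5R,6S) in the cyclohexenyl name (C3″ S, C4″ S, C5″ R in the numbering below). The enantiomer of VANOL is chosen so that its borate gives the (5R,6S) series in step 8.

Abbreviations: prenyl = 3-methylbut-2-en-1-yl; MOM = methoxymethyl; Piv = 2,2-dimethylpropanoyl; TBS = tert-butyldimethylsilyl; R* = (1S,5R,6S)-5-[2,4-bis(pivaloyloxy)phenyl]-6-[2-hydroxy-3-prenyl-4-(pivaloyloxy)benzoyl]-3-methylcyclohex-2-en-1-yl.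

## Analysis of the target

The target 24 is a flavone (rings A, C and B; atoms O1, C2–C8a and C1′–C6′) that carries a methylcyclohexene (ring D) at C8. In ring D, C1″ bears the methyl group, C1″=C2″ is the alkene, C3″ is bonded to C8, C4″ bears the 2,4-dihydroxy-3-prenylbenzoyl group, C5″ bears the 2,4-dihydroxyphenyl group and C6″ is CH2. The three stereocentres C3″, C4″ and C5″ are contiguous and all-trans, so all three large groups are equatorial. C4″ is alpha to the aryl ketone and can epimerise, whereas C3″ and C5″ are fixed once set. C3″ is both allylic (C2″=C1″, with a tertiary far terminus) and benzylic to the phloroglucinol ring A; the bond C8–C3″ is therefore the one that a cyclohexenyl cation and an electron-rich arene form. The sensitive groups are seven phenols, an O-prenyl ether at C4′ (labile to acid and to electrophiles), two C-prenyl groups that each sit next to a free OH (chroman formation under acid), and the ring alkene. Hydrogenolysis, strong acid and oxidants are therefore excluded at late stages. The hard points are the all-trans (exo) relation, which a [4+2] cycloaddition does not favour, the C8 versus C6 regiochemistry on ring A, and a final deprotection that must not be acidic.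

## Retrosynthetic reasoning

**Ring C and the protecting groups.** Target 24 is traced to its silyl/pivalate-protected form 23, so that the last step is a base-mediated methanolysis that does not touch the O-prenyl ether. In 23 the O1–C2 bond is cut, which gives the 2-prenyl-1,3-diketone 22. In 22 only the ring A oxygen next to C3″ is free, so ring closure can only give the 8-substituted flavone. The C3-prenyl bond is cut next (C-alkylation of diketone 21). The bond between the acetyl carbon and the ring B carbonyl is then cut, which gives methyl ketone 15 and aroyl chloride 20. Building the flavone after the union, and not before, keeps the O-prenyl ether out of the acidic key step.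

**C8–C3″ (key disconnection).** Ketone 15 is the bis-silyl ether of triol 14. In 14 the bond between ring A and C3″ is cut. The forward reaction is a Friedel–Crafts allylation of phloroacetophenone 12 by the cyclohexenyl cation 13, which is released from allylic acetate 11. The cut is made here for three reasons. First, 12 is symmetric: its two free ring positions are equivalent, so the C6/C8 question of a preformed flavone cannot arise. Second, the cation is planar at C3″, so the configuration of the acetate carbon in 11 does not matter. Third, the incoming arene is expected to add trans to the C4″ aroyl group, which already stands trans to the C5″ aryl group, and this is the all-trans triad of the target. The step has to form a C–C bond at the secondary terminus of an unsymmetrical allyl cation, on one face, with an unfunctionalised arene.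

**Ring D.** Acetate 11 is cut at C3″–C4″ and C5″–C6″, which gives chalcone 8 and dienyl acetate 10. The forward [4+2] cycloaddition only has to set C4″ and C5″. The trans relation comes from the E-alkene of 8 and the absolute sense comes from a chiral borate bound to the free 2′-OH and the carbonyl group. The endo/exo ratio, which is the weak point of the cycloaddition in this family, is irrelevant because the third centre is erased in the key step.

**Building blocks.** Chalcone 8 is the tripivalate of chalcone 7. The pivalates make the resorcinol ring a poor Friedel–Crafts partner in the key step and are removed by methanolysis at the end. Chalcone 7 comes from its MOM ether 6, which is cut at the enone C=C into ketone 3 and aldehyde 5 (Claisen–Schmidt). Ketone 3 comes from 2 and from 1, and aldehyde 5 from 4. Diene 10 comes from enal 9. Aroyl chloride 20 comes from acid 18 through silyl ester 19, and 18 from ester 17 and from 16.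

## Alternatives that were turned down

**Alternative 1:** (the textbook route) Cut C3″–C4″ and C5″–C6″ with the whole flavone in place. The forward step is a [4+2] cycloaddition of chalcone 7 (or 8) with the flavone diene A1 under chiral borate catalysis. It was turned down for three reasons. The target is the exo adduct and the cycloaddition has no built-in exo preference, so a large part of two fully elaborated halves would be lost in the last C–C bond formation. A1 needs a C8-functionalised 3-prenylflavone that already carries the O-prenyl ether, and its electron-rich diene next to the 7-OH is prone to cyclisation and polymerisation. All three stereocentres would rest on one late step.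

**Alternative 2:** Cut C8–C3″ at the dienone level. The amine-catalysed annulation of 9 with aryl enal A2 would give dienal A3 with C5″ set by iminium catalysis. Aryl addition and oxidation would give dienone A4, and an acid-catalysed conjugate Friedel–Crafts addition of 12 at C3″ would follow. It was turned down because C4″ is trigonal when the C–C bond forms, so C5″ (1,3 to C3″) is the only control element. With the C5″ aryl group pseudo-axial to avoid the aroyl group, the arene is expected to add anti to it. That gives the 3″,5″-trans (endo-type) series and not the all-trans target. A correction by retro-Friedel–Crafts equilibration of an acylphloroglucinol cannot be relied on.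

**Alternative 3:** Cut C8–C3″ with the methyl group added last. A ring A organocopper reagent would add to cyclohexenone A5 trans to the C4″ substituent, and the enolate would be trapped and methylated to form C1″(Me)=C2″. It was turned down for step economy and compatibility. The ring A nucleophile would have to be a 2,6-dioxygenated aryl metal with a masked acetyl group, the C4″–H of A5 is doubly activated and acidic, the ester protecting groups do not survive the organometallic, and three steps would be spent on one methyl-bearing alkene.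

Key step: step 9

## Route

Step 1
Reactants: 1 2,4-dihydroxyacetophenone
Product: 2 1-[2,4-dihydroxy-3-(3-methylbut-2-en-1-yl)phenyl]ethan-1-one
Conditions: prenyl bromide (1.0 equiv), KOH (10% aq), 0 °C to rt; chromatography
Reagents that add atoms: prenyl bromide, CC(C)=CCBr
Why: Phenoxide C-alkylation in water; the carbon between the two oxygens (C3) is the most nucleophilic ring position, and the 5-prenyl and O-prenyl isomers that also form are separated.

Step 2
Reactants: 2 1-[2,4-dihydroxy-3-(3-methylbut-2-en-1-yl)phenyl]ethan-1-one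
Product: 3 1-[2-hydroxy-4-(methoxymethoxy)-3-prenylphenyl]ethan-1-one
Conditions: MOMCl (1.1 equiv), K2CO3, acetone, rt
Reagents that add atoms: chloromethyl methyl ether, COCCl
Why: Williamson etherification; the 2-OH is held in a hydrogen bond to the acetyl group, so only the 4-OH reacts.

Step 3
Reactants: 4 2,4-dihydroxybenzaldehyde
Product: 5 2,4-bis(methoxymethoxy)benzaldehyde
Conditions: MOMCl (2.5 equiv), iPr2NEt, CH2Cl2, 0 °C to rt
Reagents that add atoms: chloromethyl methyl ether, COCCl
Why: Exhaustive etherification with excess reagent; the acetals make the aldehyde stable to the hydroxide of the next step.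

Step 4
Reactants: 3 1-[2-hydroxy-4-(methoxymethoxy)-3-prenylphenyl]ethan-1-one; 5 2,4-bis(methoxymethoxy)benzaldehyde
Product: 6 (2E)-3-[2,4-bis(methoxymethoxy)phenyl]-1-[2-hydroxy-4-(methoxymethoxy)-3-prenylphenyl]prop-2-en-1-one
Conditions: KOH (40% aq), EtOH, rt
Reagents that add atoms: none
Why: Claisen–Schmidt condensation; the E1cB dehydration gives the E-enone, and the acetals and the prenyl group are inert to hydroxide, which acts as a catalyst.

Step 5
Reactants: 6 (2E)-3-[2,4-bis(methoxymethoxy)phenyl]-1-[2-hydroxy-4-(methoxymethoxy)-3-prenylphenyl]prop-2-en-1-one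
Product: 7 (2E)-1-[2,4-dihydroxy-3-prenylphenyl]-3-(2,4-dihydroxyphenyl)prop-2-en-1-one
Conditions: HCl (3 M aq, cat.), MeOH, rt to 40 °C
Reagents that add atoms: none
Why: Acid-catalysed acetal methanolysis; dilute acid near room temperature should leave the prenyl group next to the chelated 2′-OH uncyclised.

Step 6
Reactants: 7 (2E)-1-[2,4-dihydroxy-3-prenylphenyl]-3-(2,4-dihydroxyphenyl)prop-2-en-1-one
Product: 8 4-{(2E)-3-[2,4-bis(pivaloyloxy)phenyl]prop-2-enoyl}-3-hydroxy-2-prenylphenyl pivalate
Conditions: PivCl (3.1 equiv), Et3N, CH2Cl2, −20 to 0 °C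
Reagents that add atoms: pivaloyl chloride, CC(C)(C)C(Cl)=O
Why: Selective O-acylation; the three unchelated phenols react, while the 2′-OH, which is chelated to the ketone and flanked by the prenyl group, stays free for the borate of step 8.

Step 7
Reactants: 9 3-methylbut-2-enal
Product: 10 (1E)-3-methylbuta-1,3-dien-1-yl acetate
Conditions: Ac2O, KOAc (0.3 equiv), 120 °C; distillation
Reagents that add atoms: acetic anhydride, CC(=O)OC(C)=O
Why: O-acetylation of the extended (gamma-deprotonated) enolate of the enal gives the dienyl acetate, mainly as the E-isomer, which is the one that reacts in step 8.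

Step 8
Reactants: 8 4-{(2E)-3-[2,4-bis(pivaloyloxy)phenyl]prop-2-enoyl}-3-hydroxy-2-prenylphenyl pivalate; 10 (1E)-3-methylbuta-1,3-dien-1-yl acetate
Product: 11 (5R,6S)-5-[2,4-bis(pivaloyloxy)phenyl]-6-[2-hydroxy-3-prenyl-4-(pivaloyloxy)benzoyl]-3-methylcyclohex-2-en-1-yl acetate (both C1 epimers)
Conditions: VANOL [3,3′-diphenyl-2,2′-binaphthalene-1,1′-diol] (20 mol%, the enantiomer that delivers the (5R,6S) adduct), BH3·THF (20 mol%), AcOH (20 mol%), THF, rt; then 8, 10 (3 equiv), PhCF3, 35 °C
Reagents that add atoms: none
Why: Diels–Alder reaction of a 2′-hydroxychalcone activated as a chiral borate chelate (phenoxide and carbonyl on boron); the acetoxy group ("ortho") and the methyl group ("para") both direct C3″ to C4″ and C6″ to C5″, the E-enone gives trans C4″/C5″ and the ligand chooses the enone face, while the endo/exo ratio at the acetoxy carbon is of no consequence.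

Step 9
Reactants: 11 (5R,6S)-5-[2,4-bis(pivaloyloxy)phenyl]-6-[2-hydroxy-3-prenyl-4-(pivaloyloxy)benzoyl]-3-methylcyclohex-2-en-1-yl acetate (both C1 epimers); 12 1-(2,4,6-trihydroxyphenyl)ethan-1-one
Product: 14 1-(2,4,6-trihydroxy-3-R*-phenyl)ethan-1-one, via allyl cation 13 (not isolated)
Conditions: 12 (3 equiv), BF3·OEt2 (0.5 equiv), CH2Cl2/MeNO2, −40 to −10 °C
Reagents that add atoms: none
Why: The Lewis acid ionises the allylic acetate, and both C1 epimers of 11 give the same cation 13, whose charge is shared by secondary C3″ and tertiary C1″. Ring A of 12 attacks through one of its two equivalent free carbons and the Wheland intermediate rearomatises; no ring is closed. The closest known reaction type is the acid-catalysed Friedel–Crafts allylation of resorcinols and acylphloroglucinols by p-menthadienyl-type cyclohexenyl cations, which puts the arene on the secondary terminus and trans to the substituent on the neighbouring sp3 carbon. C3″ is controlled in the same way here: the C4″ aroyl and C5″ aryl groups are trans-diequatorial in the half-chair cation, and the arene should add on the face anti to the C4″ aroyl group, which gives the all-trans triad. The step needs C3″ over C1″ selectivity, and this should follow from the bulk of the 2,6-dioxygenated arene, which disfavours a quaternary benzylic carbon, and from the trisubstituted alkene that C3″ attack keeps. It needs C- over O-alkylation, and aryl allyl ethers, including one formed reversibly by the chelated 2′-OH, re-ionise under the conditions, whereas the C–C bond does not. It needs mono-alkylation, which the excess of 12 should secure. It also needs capture of 13 to outrun loss of the C4″ proton, which low temperature and a high concentration of nucleophile favour; the pivalates keep the resorcinol ring of 11 from competing as a nucleophile.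

Step 10
Reactants: 14 1-(2,4,6-trihydroxy-3-R*-phenyl)ethan-1-one
Product: 15 1-{4,6-bis[(tert-butyldimethylsilyl)oxy]-2-hydroxy-3-R*-phenyl}ethan-1-one
Conditions: TBSCl (2.2 equiv), imidazole, DMF, 0 °C
Reagents that add atoms: tert-butyldimethylsilyl chloride, CC(C)(C)[Si](C)(C)Cl
Why: Steric selection in silylation; the two ring A hydroxyls that have a ring hydrogen as neighbour react, while the 2-OH (between the acetyl group and R*) and the chelated 2′-OH of the aroyl ring are both hindered and hydrogen-bonded and should stay free.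

Step 11
Reactants: 16 methyl 2,4-dihydroxybenzoate
Product: 17 methyl 2-hydroxy-4-(prenyloxy)benzoate
Conditions: prenyl bromide (1.1 equiv), K2CO3, acetone, reflux
Reagents that add atoms: prenyl bromide, CC(C)=CCBr
Why: Williamson etherification of the unchelated 4-OH; the 2-OH is hydrogen-bonded to the ester and is left.

Step 12
Reactants: 17 methyl 2-hydroxy-4-(prenyloxy)benzoate
Product: 18 2-hydroxy-4-(prenyloxy)benzoic acid
Conditions: NaOH (aq), MeOH/THF, 50 °C; then cold dilute HCl to pH 4
Reagents that add atoms: sodium hydroxide, [Na+].[OH-]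
Why: Ester saponification; the prenyl ether is stable to base and to a brief, cold, weakly acidic work-up.

Step 13
Reactants: 18 2-hydroxy-4-(prenyloxy)benzoic acid
Product: 20 2-[(tert-butyldimethylsilyl)oxy]-4-(prenyloxy)benzoyl chloride, via silyl ester 19 (not isolated)
Conditions: TBSCl (2.2 equiv), imidazole, CH2Cl2, rt; filter, concentrate; then (COCl)2 (1.2 equiv), DMF (cat.), CH2Cl2, 0 °C to rt
Reagents that add atoms: tert-butyldimethylsilyl chloride, CC(C)(C)[Si](C)(C)Cl; oxalyl chloride, ClC(=O)C(Cl)=O
Why: Bis-silylation gives the silyl ester and silyl ether; the Vilsmeier reagent turns the silyl ester into the acid chloride with release of the silyl chloride and no HCl, which spares the prenyl ether and the aryl silyl ether.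

Step 14
Reactants: 15 1-{4,6-bis[(tert-butyldimethylsilyl)oxy]-2-hydroxy-3-R*-phenyl}ethan-1-one; 20 2-[(tert-butyldimethylsilyl)oxy]-4-(prenyloxy)benzoyl chloride
Product: 21 1-{4,6-bis[(tert-butyldimethylsilyl)oxy]-2-hydroxy-3-R*-phenyl}-3-{2-[(tert-butyldimethylsilyl)oxy]-4-(prenyloxy)phenyl}propane-1,3-dione
Conditions: LiN(SiMe3)2 (4.2 equiv), THF, −78 °C; then 20 (1.2 equiv), −78 to −20 °C; aq NH4Cl
Reagents that add atoms: none
Why: Direct C-acylation of the lithium enolate of a polylithiated hydroxyacetophenone (the one-pot form of the Baker–Venkataraman diketone synthesis); the two hindered lithium phenoxides are poor nucleophiles, and an O-acyl ester on the ring A 2-oxygen would rearrange to the same diketone; the pivalates have no alpha-hydrogen and should survive at low temperature.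

Step 15
Reactants: 21 1-{4,6-bis[(tert-butyldimethylsilyl)oxy]-2-hydroxy-3-R*-phenyl}-3-{2-[(tert-butyldimethylsilyl)oxy]-4-(prenyloxy)phenyl}propane-1,3-dione
Product: 22 1-{4,6-bis[(tert-butyldimethylsilyl)oxy]-2-hydroxy-3-R*-phenyl}-3-{2-[(tert-butyldimethylsilyl)oxy]-4-(prenyloxy)phenyl}-2-prenylpropane-1,3-dione (epimers at C2 of the dione)
Conditions: prenyl bromide (1.2 equiv), K2CO3, acetone, rt
Reagents that add atoms: prenyl bromide, CC(C)=CCBr
Why: C-alkylation of the 1,3-diketone, the most acidic and softest nucleophile present; the two chelated phenols are not alkylated under these conditions, and the new centre disappears in step 16.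

Step 16
Reactants: 22 1-{4,6-bis[(tert-butyldimethylsilyl)oxy]-2-hydroxy-3-R*-phenyl}-3-{2-[(tert-butyldimethylsilyl)oxy]-4-(prenyloxy)phenyl}-2-prenylpropane-1,3-dione (epimers at C2 of the dione)
Product: 23 5,7-bis[(tert-butyldimethylsilyl)oxy]-2-{2-[(tert-butyldimethylsilyl)oxy]-4-(prenyloxy)phenyl}-3-prenyl-8-R*-4H-chromen-4-one
Conditions: TsOH·H2O (10 mol%), CH2Cl2, 4 Å molecular sieves, rt
Reagents that add atoms: none
Why: Cyclodehydration (hemiketal formation, then loss of water) closes ring C by 6-exo attack of the only free ring A hydroxyl, the one next to C3″, on the ring B carbonyl, which fixes the 8-substituted flavone; the silylated 5-O and 2′-O cannot compete.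

Step 17
Reactants: 23 5,7-bis[(tert-butyldimethylsilyl)oxy]-2-{2-[(tert-butyldimethylsilyl)oxy]-4-(prenyloxy)phenyl}-3-prenyl-8-R*-4H-chromen-4-one
Product: 24 8-[(1S,5R,6S)-6-(2,4-dihydroxy-3-prenylbenzoyl)-5-(2,4-dihydroxyphenyl)-3-methylcyclohex-2-en-1-yl]-5,7-dihydroxy-2-[2-hydroxy-4-(prenyloxy)phenyl]-3-prenyl-4H-chromen-4-one
Conditions: K2CO3, MeOH (degassed), argon, rt to 40 °C; buffer to pH 6
Reagents that add atoms: none
Why: Base-catalysed methanolysis cleaves the three aryl silyl ethers and the three aryl pivalates in one operation without acid, so the O-prenyl ether and both C-prenyl groups are untouched; any epimerisation at C4″ under base returns the more stable all-trans arrangement.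

## Compound list

1 | 2,4-dihydroxyacetophenone | CC(=O)c1ccc(O)cc1O | starting material
2 | 1-[2,4-dihydroxy-3-prenylphenyl]ethan-1-one | CC(=O)c1ccc(O)c(CC=C(C)C)c1O | intermediate
3 | 1-[2-hydroxy-4-(methoxymethoxy)-3-prenylphenyl]ethan-1-one | CC(=O)c1ccc(OCOC)c(CC=C(C)C)c1O | intermediate
4 | 2,4-dihydroxybenzaldehyde | O=Cc1ccc(O)cc1O | starting material
5 | 2,4-bis(methoxymethoxy)benzaldehyde | COCOc1ccc(C=O)c(OCOC)c1 | intermediate
6 | (2E)-3-[2,4-bis(methoxymethoxy)phenyl]-1-[2-hydroxy-4-(methoxymethoxy)-3-prenylphenyl]prop-2-en-1-one | COCOc1ccc(/C=C/C(=O)c2ccc(OCOC)c(CC=C(C)C)c2O)c(OCOC)c1 | intermediate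
7 | (2E)-1-[2,4-dihydroxy-3-prenylphenyl]-3-(2,4-dihydroxyphenyl)prop-2-en-1-one | Oc1ccc(/C=C/C(=O)c2ccc(O)c(CC=C(C)C)c2O)c(O)c1 | intermediate
8 | 4-{(2E)-3-[2,4-bis(pivaloyloxy)phenyl]prop-2-enoyl}-3-hydroxy-2-prenylphenyl pivalate | CC(C)(C)C(=O)Oc1ccc(/C=C/C(=O)c2ccc(OC(=O)C(C)(C)C)c(CC=C(C)C)c2O)c(OC(=O)C(C)(C)C)c1 | intermediate
9 | 3-methylbut-2-enal | CC(C)=CC=O | starting material
10 | (1E)-3-methylbuta-1,3-dien-1-yl acetate | CC(=O)O/C=C/C(C)=C | intermediate
11 | (5R,6S)-5-[2,4-bis(pivaloyloxy)phenyl]-6-[2-hydroxy-3-prenyl-4-(pivaloyloxy)benzoyl]-3-methylcyclohex-2-en-1-yl acetate, C1 epimers | CC(=O)OC1C=C(C)C[C@@H](c2ccc(OC(=O)C(C)(C)C)cc2OC(=O)C(C)(C)C)[C@@H]1C(=O)c1ccc(OC(=O)C(C)(C)C)c(CC=C(C)C)c1O | intermediate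
12 | 1-(2,4,6-trihydroxyphenyl)ethan-1-one | CC(=O)c1c(O)cc(O)cc1O | starting material
13 | 5-[2,4-bis(pivaloyloxy)phenyl]-6-[2-hydroxy-3-prenyl-4-(pivaloyloxy)benzoyl]-3-methylcyclohex-2-en-1-ylium, configured at both centres as in 11 | [CH+]1C=C(C)C[C@@H](c2ccc(OC(=O)C(C)(C)C)cc2OC(=O)C(C)(C)C)[C@@H]1C(=O)c1ccc(OC(=O)C(C)(C)C)c(CC=C(C)C)c1O | intermediate
14 | 1-(2,4,6-trihydroxy-3-R*-phenyl)ethan-1-one | CC(=O)c1c(O)cc(O)c([C@H]2C=C(C)C[C@@H](c3ccc(OC(=O)C(C)(C)C)cc3OC(=O)C(C)(C)C)[C@@H]2C(=O)c2ccc(OC(=O)C(C)(C)C)c(CC=C(C)C)c2O)c1O | intermediate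
15 | 1-{4,6-bis[(tert-butyldimethylsilyl)oxy]-2-hydroxy-3-R*-phenyl}ethan-1-one | CC(=O)c1c(O[Si](C)(C)C(C)(C)C)cc(O[Si](C)(C)C(C)(C)C)c([C@H]2C=C(C)C[C@@H](c3ccc(OC(=O)C(C)(C)C)cc3OC(=O)C(C)(C)C)[C@@H]2C(=O)c2ccc(OC(=O)C(C)(C)C)c(CC=C(C)C)c2O)c1O | intermediate
16 | methyl 2,4-dihydroxybenzoate | COC(=O)c1ccc(O)cc1O | starting material
17 | methyl 2-hydroxy-4-(prenyloxy)benzoate | COC(=O)c1ccc(OCC=C(C)C)cc1O | intermediate
18 | 2-hydroxy-4-(prenyloxy)benzoic acid | OC(=O)c1ccc(OCC=C(C)C)cc1O | intermediate
19 | tert-butyldimethylsilyl 2-[(tert-butyldimethylsilyl)oxy]-4-(prenyloxy)benzoate | CC(C)=CCOc1ccc(C(=O)O[Si](C)(C)C(C)(C)C)c(O[Si](C)(C)C(C)(C)C)c1 | intermediate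
20 | 2-[(tert-butyldimethylsilyl)oxy]-4-(prenyloxy)benzoyl chloride | CC(C)=CCOc1ccc(C(Cl)=O)c(O[Si](C)(C)C(C)(C)C)c1 | intermediate
21 | 1-{4,6-bis[(tert-butyldimethylsilyl)oxy]-2-hydroxy-3-R*-phenyl}-3-{2-[(tert-butyldimethylsilyl)oxy]-4-(prenyloxy)phenyl}propane-1,3-dione | CC(C)=CCOc1ccc(C(=O)CC(=O)c2c(O[Si](C)(C)C(C)(C)C)cc(O[Si](C)(C)C(C)(C)C)c([C@H]3C=C(C)C[C@@H](c4ccc(OC(=O)C(C)(C)C)cc4OC(=O)C(C)(C)C)[C@@H]3C(=O)c3ccc(OC(=O)C(C)(C)C)c(CC=C(C)C)c3O)c2O)c(O[Si](C)(C)C(C)(C)C)c1 | intermediate
22 | 2-prenyl derivative of 21 (epimers at C2 of the dione) | CC(C)=CCOc1ccc(C(=O)C(CC=C(C)C)C(=O)c2c(O[Si](C)(C)C(C)(C)C)cc(O[Si](C)(C)C(C)(C)C)c([C@H]3C=C(C)C[C@@H](c4ccc(OC(=O)C(C)(C)C)cc4OC(=O)C(C)(C)C)[C@@H]3C(=O)c3ccc(OC(=O)C(C)(C)C)c(CC=C(C)C)c3O)c2O)c(O[Si](C)(C)C(C)(C)C)c1 | intermediate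
23 | 5,7-bis[(tert-butyldimethylsilyl)oxy]-2-{2-[(tert-butyldimethylsilyl)oxy]-4-(prenyloxy)phenyl}-3-prenyl-8-R*-4H-chromen-4-one | CC(C)=CCOc1ccc(-c2oc3c([C@H]4C=C(C)C[C@@H](c5ccc(OC(=O)C(C)(C)C)cc5OC(=O)C(C)(C)C)[C@@H]4C(=O)c4ccc(OC(=O)C(C)(C)C)c(CC=C(C)C)c4O)c(O[Si](C)(C)C(C)(C)C)cc(O[Si](C)(C)C(C)(C)C)c3c(=O)c2CC=C(C)C)c(O[Si](C)(C)C(C)(C)C)c1 | intermediate
24 | 8-[(1S,5R,6S)-6-(2,4-dihydroxy-3-prenylbenzoyl)-5-(2,4-dihydroxyphenyl)-3-methylcyclohex-2-en-1-yl]-5,7-dihydroxy-2-[2-hydroxy-4-(prenyloxy)phenyl]-3-prenyl-4H-chromen-4-one | CC(C)=CCOc1ccc(-c2oc3c([C@H]4C=C(C)C[C@@H](c5ccc(O)cc5O)[C@@H]4C(=O)c4ccc(O)c(CC=C(C)C)c4O)c(O)cc(O)c3c(=O)c2CC=C(C)C)c(O)c1 | target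

## Step count and least certain steps

Total: 17 steps. Longest linear sequence: 12 steps (1, 2, 4, 5, 6, 8, 9, 10, 14, 15, 16, 17).

**Step 9 (key step).** The most likely failure is loss of the acidified C4″ proton from cation 13, or acid-promoted elimination of acetic acid from 11, before the arene arrives. That leads into a cross-conjugated dienone pathway in which C4″ is trigonal, so the arene would add under the control of C5″ alone and the selectivity at C3″ would erode or invert. Lesser risks are attack at the tertiary terminus C1″, reversible trapping of the cation by the chelated 2′-OH, and acid-induced cyclisation of the C-prenyl group onto that hydroxyl. The fallback sets out from 12 and 8 and comes back at 14. Compound 12 is iodinated (N-iodosuccinimide) to 1-(2,4,6-trihydroxy-3-iodophenyl)ethan-1-one F1 and peracetylated to 2-acetyl-4-iodobenzene-1,3,5-triyl triacetate F2. A Stille coupling with (E)-tributyl(3-methylbuta-1,3-dien-1-yl)stannane [Pd(PPh3)4, toluene] gives 2-acetyl-4-[(1E)-3-methylbuta-1,3-dien-1-yl]benzene-1,3,5-triyl triacetate F3. The borate-catalysed Diels–Alder reaction of F3 with 8 under the conditions of step 8, using the VANOL enantiomer that leads to 14, gives exo and endo adducts, from which the exo adduct, the ring A triacetate of 14 F4, is separated. Brief treatment with K2CO3 in MeOH at 0 °C, where aryl acetates are cleaved much faster than aryl pivalates, returns 14.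

**Step 8.** The oxygenated diene may react slowly or with poor facial selectivity on the borate, and the adduct may lose acetic acid on the Lewis-acidic boron. The fallback sets out from 8 and 10 and comes back at 11. An uncatalysed cycloaddition in toluene at 90–110 °C (radical inhibitor) gives racemic material. Preparative chromatography on a chiral stationary phase separates 11 from its (5S,6R) enantiomer F5, which is discarded.

**Step 10.** The second silyl group may go onto the ring A hydroxyl next to C3″ instead of the one next to the ring hydrogen, or a third silylation may occur; either would spoil the regiochemistry of ring C closure. The fallback sets out from 12 and 11 and comes back at 15. Compound 12 is silylated first (TBSCl, 2.1 equiv, imidazole) to 1-{2-hydroxy-4,6-bis[(tert-butyldimethylsilyl)oxy]phenyl}ethan-1-one F6, which is used in place of 12 in step 9. The position next to its free hydroxyl is the less hindered one, so the coupling should give 15 directly.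

**Step 15.** O-alkylation of the diketone, premature closure of 21 to a 3-unsubstituted flavone, or base-induced loss of an aryl silyl ether may compete with C-prenylation. The fallback sets out from 15 and comes back at 22. The acetyl group of 15 is alkylated first [LiN(SiMe3)2, 3.1 equiv, then prenyl bromide, THF, −78 to 0 °C] to 1-{4,6-bis[(tert-butyldimethylsilyl)oxy]-2-hydroxy-3-R*-phenyl}-5-methylhex-4-en-1-one F7. C-acylation of its enolate with 20 under the conditions of step 14 then gives 22.

## Further compounds

F1 | step 9 | 1-(2,4,6-trihydroxy-3-iodophenyl)ethan-1-one | CC(=O)c1c(O)cc(O)c(I)c1O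
F2 | step 9 | 2-acetyl-4-iodobenzene-1,3,5-triyl triacetate | CC(=O)Oc1cc(OC(C)=O)c(C(C)=O)c(OC(C)=O)c1I
F3 | step 9 | 2-acetyl-4-[(1E)-3-methylbuta-1,3-dien-1-yl]benzene-1,3,5-triyl triacetate | CC(=O)Oc1cc(OC(C)=O)c(C(C)=O)c(OC(C)=O)c1/C=C/C(C)=C
F4 | step 9 | 2-acetyl-4-R*-benzene-1,3,5-triyl triacetate (ring A triacetate of 14) | CC(=O)Oc1cc(OC(C)=O)c(C(C)=O)c(OC(C)=O)c1[C@H]1C=C(C)C[C@@H](c2ccc(OC(=O)C(C)(C)C)cc2OC(=O)C(C)(C)C)[C@@H]1C(=O)c1ccc(OC(=O)C(C)(C)C)c(CC=C(C)C)c1O
F5 | step 8 | (5S,6R)-5-[2,4-bis(pivaloyloxy)phenyl]-6-[2-hydroxy-3-prenyl-4-(pivaloyloxy)benzoyl]-3-methylcyclohex-2-en-1-yl acetate (enantiomer of 11, C1 epimers) | CC(=O)OC1C=C(C)C[C@H](c2ccc(OC(=O)C(C)(C)C)cc2OC(=O)C(C)(C)C)[C@H]1C(=O)c1ccc(OC(=O)C(C)(C)C)c(CC=C(C)C)c1O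
F6 | step 10 | 1-{2-hydroxy-4,6-bis[(tert-butyldimethylsilyl)oxy]phenyl}ethan-1-one | CC(=O)c1c(O)cc(O[Si](C)(C)C(C)(C)C)cc1O[Si](C)(C)C(C)(C)C
F7 | step 15 | 1-{4,6-bis[(tert-butyldimethylsilyl)oxy]-2-hydroxy-3-R*-phenyl}-5-methylhex-4-en-1-one | CC(C)=CCCC(=O)c1c(O[Si](C)(C)C(C)(C)C)cc(O[Si](C)(C)C(C)(C)C)c([C@H]2C=C(C)C[C@@H](c3ccc(OC(=O)C(C)(C)C)cc3OC(=O)C(C)(C)C)[C@@H]2C(=O)c2ccc(OC(=O)C(C)(C)C)c(CC=C(C)C)c2O)c1O
A1 | alternative 1 | 5,7-dihydroxy-2-[2-hydroxy-4-(prenyloxy)phenyl]-8-[(1E)-3-methylbuta-1,3-dien-1-yl]-3-prenyl-4H-chromen-4-one | CC(C)=CCOc1ccc(-c2oc3c(/C=C/C(C)=C)c(O)cc(O)c3c(=O)c2CC=C(C)C)c(O)c1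
A2 | alternative 2 | (2E)-3-{2,4-bis[(tert-butyldimethylsilyl)oxy]phenyl}prop-2-enal | O=C/C=C/c1ccc(O[Si](C)(C)C(C)(C)C)cc1O[Si](C)(C)C(C)(C)C
A3 | alternative 2 | 6-{2,4-bis[(tert-butyldimethylsilyl)oxy]phenyl}-4-methylcyclohexa-1,3-diene-1-carbaldehyde, C6 configured as C5″ of the target | CC1=CC=C(C=O)[C@H](c2ccc(O[Si](C)(C)C(C)(C)C)cc2O[Si](C)(C)C(C)(C)C)C1
A4 | alternative 2 | [2,4-bis(methoxymethoxy)-3-prenylphenyl](6-{2,4-bis[(tert-butyldimethylsilyl)oxy]phenyl}-4-methylcyclohexa-1,3-dien-1-yl)methanone, C6 configured as C5″ of the target | CC1=CC=C(C(=O)c2ccc(OCOC)c(CC=C(C)C)c2OCOC)[C@H](c2ccc(O[Si](C)(C)C(C)(C)C)cc2O[Si](C)(C)C(C)(C)C)C1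
A5 | alternative 3 | trans-5-[2,4-bis(pivaloyloxy)phenyl]-4-[2-hydroxy-3-prenyl-4-(pivaloyloxy)benzoyl]cyclohex-2-en-1-one, configured as C4″ and C5″ of the target | O=C1C=C[C@@H](C(=O)c2ccc(OC(=O)C(C)(C)C)c(CC=C(C)C)c2O)[C@H](c2ccc(OC(=O)C(C)(C)C)cc2OC(=O)C(C)(C)C)C1
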